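The rate constants were chosen freely; the flask was simulated.

How much target stands after 20 min in flasks that differ in their charge of starting material, and how does that number move along the row?

| flask | starting material | partner | third reagent | gas | time |
|---|---|---|---|---|---|
| north | 0.0060 M | 0.0250 M | 0.0600 M | 2.8 mM (held) | 20 min |
| south-west | 0.015 M | 0.0250 M | 0.0600 M | 2.8 mM (held) | 20 min |
| west | 0.050 M | 0.0250 M | 0.0600 M | 2.8 mM (held) | 20 min |

    starting material + partner → intermediate A (k1 = 2.56 M⁻¹ min⁻¹)
    third reagent + intermediate B → target (k2 = 1.78 M⁻¹ min⁻¹)
    second reagent + intermediate A → intermediate B (k3 = 14.6 M⁻¹ min⁻¹)
    gas ⇌ second reagent, rate k4*(csat - [second reagent]) (k4 = 6.18 min⁻¹, csat = 2.8 mM)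
    starting material + second reagent → side product (k5 = 3.70 M⁻¹ min⁻¹)

- [target] at the end for north, south-west, west, in this order
- how that number moves from the first to the last of them (falls, then rises / hardly changes / rises all the way / falls all the way / rises, then falls)

- at the start none of second reagent is dissolved
- "hardly changes" means that all values lie within two and a half points (for a concentration: within two and a half percent of the largest)
- run time (north): 20 min

I would count turnovers. While a step's other reactant stays near a fixed level, the step is pseudo-first-order: each molecule meets a steady pace, and pace times run time is that step's count of turnovers.

Gas refills second reagent at 6.18 min⁻¹, faster than even the 0.915 min⁻¹ at which west could use it with its whole charge, so I hold second reagent at 2.8 mM. With partner and third reagent at their charges, starting material gets 1.28 turnovers towards intermediate A and 0.207 towards side product, together 1.49. Intermediate B gets 2.14 towards target, and intermediate A gets 0.818 towards intermediate B, fewer than either neighbouring step.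

The usual sum for steps in a row turns these counts into 13.1%. Call this the chain share, the fraction of the charged starting material that has become target while partner stands at its charge.

The charge of starting material appears nowhere in the counts, so north and south-west start with the same share. North gives 7.85 × 10⁻⁴ M. South-west gives somewhat less than 0.00196 M, because its charge is 60.0% of partner against 24.0% in north, so its partner sinks further. In west, partner is the limiting reagent: its 0.0250 M covers half of the charge. I expect less than 0.00654 M there, but still a rise, since 0.0250 M exceeds the whole charge of south-west.

The forecast gives 7.400 × 10⁻⁴ M, 0.00173 M and 0.00235 M, so rises all the way, with its first value just below my north figure, and says “target rises throughout, though sublinearly because partner depletes”.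

The simulation gives 7.47 × 10⁻⁴ M, 0.00173 M and 0.00431 M: rises all the way.

Against the chain share of 13.1%, north reaches 12.4% of its charge with 85% of partner left, south-west 11.5% with 65% left, and west 8.62% with 19% left. In north, intermediate A passes on with a half-life of 17.0 min, longer than the 6.6 min of intermediate B at the end, and at that time intermediate A holds 39.3% of the charge against 11.8% for intermediate B.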